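**Retrosynthetic overview**
1. Target 24 ⇐ (8S)-hydroxy macrocycle 23 by Mitsunobu methacrylation with inversion at C8.
2. 23 ⇐ acyclic bromo aldehyde 21: the ten-membered ring is closed last at C8–C9 by adding a 2-acylallylchromium (a β-acyl carbanion, homoenolate-type donor) to the C8 aldehyde.
3. 21 ⇐ butenolide 18 ⇐ epoxy aldehyde 8 + (Z)-β-iodo enoate 15: C6–C7 bond by Ni/Cr coupling (β-acylvinyl anion equivalent) followed by lactonization.
4. 8 ⇐ nerol (Sharpless epoxidation, ozonolysis, 2-lithioallyl ether addition, oxidation); 15 ⇐ silyl propargyl ether (ynoate, iodo-aldol with CH2O).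
5. Ring order: oxirane (step 1), butenolide (step 9), ten-membered carbocycle (step 13).

Assumption: carbons are called by germacrane numbers (C1 ketone, C4/C5 epoxide, C6 lactone carbinol, C7=C11 butenolide olefin, C8 ester carbinol, C10=C14 methylene, C12 lactone carbonyl, C13 acetoxymethyl carbon, C15 methyl); the epoxide is cis (C3 and C6 on the same side), so the Z-allylic alcohol nerol is the correct precursor.

**Step 1**
Reactants: 1 nerol [(2Z)-3,7-dimethylocta-2,6-dien-1-ol]
Product: 2 (2R,3S)-2,3-epoxynerol {[(2R,3S)-3-methyl-3-(4-methylpent-3-en-1-yl)oxiran-2-yl]methanol}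
Conditions: Ti(OiPr)4 (5 mol%), D-(−)-diethyl tartrate (7 mol%), t-BuOOH, 4 Å MS, CH2Cl2, −20 °C
Reagents that add atoms: tert-butyl hydroperoxide, CC(C)(C)OO
Why: Sharpless asymmetric epoxidation epoxidizes only the allylic olefin, and the D-(−)-tartrate complex delivers oxygen to the face that gives (2R,3S), which is C5 (R) and C4 (S) of the target with the cis relationship coming from the Z olefin.

**Step 2**
Reactants: 2 (2R,3S)-2,3-epoxynerol
Product: 3 3-[(2S,3R)-3-(hydroxymethyl)-2-methyloxiran-2-yl]propanal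
Conditions: O3, NaHCO3, CH2Cl2/MeOH, −78 °C; then Me2S, −78 → 25 °C
Reagents that add atoms: ozone, [O-][O+]=O
Why: Ozonolysis cleaves the electron-rich trisubstituted olefin to the C1 aldehyde (acetone is lost) and leaves the epoxide and the alcohol untouched.

**Step 3**
Reactants: 4 2-bromoprop-2-en-1-ol
Product: 5 [(2-bromoprop-2-en-1-yl)oxy](tert-butyl)dimethylsilane
Conditions: TBSCl, imidazole, CH2Cl2, 0 → 25 °C
Reagents that add atoms: tert-butyldimethylsilyl chloride, CC(C)(C)[Si](C)(C)Cl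
Why: Imidazole-promoted silylation masks the allylic alcohol (the later C9 oxygen) so that the vinyl bromide can be lithiated.

**Step 4**
Reactants: 5 [(2-bromoprop-2-en-1-yl)oxy](tert-butyl)dimethylsilane; 3 3-[(2S,3R)-3-(hydroxymethyl)-2-methyloxiran-2-yl]propanal
Product: 7 1-[(2S,3R)-3-(hydroxymethyl)-2-methyloxiran-2-yl]-4-{[(tert-butyldimethylsilyl)oxy]methyl}pent-4-en-3-ol (C1 epimers), via vinyllithium reagent 6 (not isolated)
Conditions: 5 (2.4 equiv), t-BuLi (4.8 equiv), Et2O, −78 °C; then 3, −78 → −40 °C; H2O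
Reagents that add atoms: none
Why: Bromine–lithium exchange followed by 1,2-addition of the vinyllithium to the aldehyde (one equivalent is used up by the free hydroxyl) attaches C10, C14 and C9; the new C1 carbinol centre is removed by oxidation in the next step and the trisubstituted epoxide is inert at −78 °C.

**Step 5**
Reactants: 7 diol (C1 epimers)
Product: 8 (2S,3S)-3-(4-{[(tert-butyldimethylsilyl)oxy]methyl}-3-oxopent-4-en-1-yl)-3-methyloxirane-2-carbaldehyde
Conditions: Dess–Martin periodinane (2.6 equiv), CH2Cl2, 0 → 25 °C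
Reagents that add atoms: none
Why: Dess–Martin oxidation converts the allylic carbinol into the C1 enone and the primary alcohol into the C6 epoxy aldehyde in one operation; the aldehyde α-carbon sits in the oxirane and does not epimerize.

**Step 6**
Reactants: 9 tert-butyldimethyl(prop-2-yn-1-yloxy)silane
Product: 11 methyl 4-[(tert-butyldimethylsilyl)oxy]but-2-ynoate, via lithium acetylide 10 (not isolated)
Conditions: n-BuLi, THF, −78 °C; then ClCO2Me, −78 → 0 °C
Reagents that add atoms: methyl chloroformate, COC(=O)Cl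
Why: Deprotonation of the terminal alkyne and acylation of the acetylide with the chloroformate (methoxycarbonylation) gives the ynoate carrying C12, C11, C7 and C8.

**Step 7**
Reactants: 11 methyl 4-[(tert-butyldimethylsilyl)oxy]but-2-ynoate
Product: 14 methyl (2Z)-2-(acetoxymethyl)-4-[(tert-butyldimethylsilyl)oxy]-3-iodobut-2-enoate, via iodomagnesium allenolate 12 (not isolated), via iodomagnesium alkoxide 13 (not isolated)
Conditions: MgI2 (1.3 equiv), monomeric CH2O (from paraformaldehyde), CH2Cl2, −40 → 0 °C; then Ac2O, pyridine, DMAP (cat.), 0 °C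
Reagents that add atoms: magnesium diiodide, [Mg+2].[I-].[I-]; formaldehyde, C=O; acetic anhydride, CC(=O)OC(C)=O
Why: Proposed new method: iodide from MgI2 adds conjugately to the ynoate to give allenolate 12, whose α-carbon adds to formaldehyde on the side away from iodine so that iodine ends cis to the ester (Z), and alkoxide 13 is acetylated in the same flask; the closest known reaction is the MgI2- or TMSI-promoted β-iodo Morita–Baylis–Hillman (iodo-aldol) coupling of propiolates with aldehydes, which is Z-selective for the same reason and is extended here to a γ-silyloxy internal ynoate and CH2O.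

**Step 8**
Reactants: 14 methyl (2Z)-2-(acetoxymethyl)-4-[(tert-butyldimethylsilyl)oxy]-3-iodobut-2-enoate
Product: 15 methyl (2Z)-2-(acetoxymethyl)-4-hydroxy-3-iodobut-2-enoate
Conditions: HF·pyridine, pyridine, THF, 0 °C
Reagents that add atoms: none
Why: Fluoride desilylation frees the C8 alcohol, which is trans to the ester in the Z isomer and cannot lactonize, whereas any E isomer closes to an iodobutenolide and is removed by chromatography.

**Step 9**
Reactants: 8 (2S,3S)-epoxy keto aldehyde; 15 methyl (2Z)-2-(acetoxymethyl)-4-hydroxy-3-iodobut-2-enoate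
Product: 18 {(5R)-5-[(2R,3S)-3-(4-{[(tert-butyldimethylsilyl)oxy]methyl}-3-oxopent-4-en-1-yl)-3-methyloxiran-2-yl]-4-(hydroxymethyl)-2-oxo-2,5-dihydrofuran-3-yl}methyl acetate, via alkenylchromium dichloride 16 (not isolated), via seco hydroxy ester 17 (not isolated)
Conditions: CrCl2 (6 equiv), NiCl2 (2 mol%), 15 (1.8 equiv), DMSO/THF, 25 °C
Reagents that add atoms: none
Why: Nozaki–Hiyama–Kishi coupling, in which zerovalent nickel inserts into the C–I bond and transmetalation gives the β-(methoxycarbonyl)alkenylchromium (a β-acylvinyl anion equivalent) that adds only to the aldehyde, anti to the epoxide C–O bond (Felkin–Anh), setting C6 as R; the resulting Z-γ-alkoxy ester lactonizes in the flask to the butenolide.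

**Step 10**
Reactants: 18 hydroxymethyl butenolide
Product: 19 {(5R)-5-[(2R,3S)-3-(4-{[(tert-butyldimethylsilyl)oxy]methyl}-3-oxopent-4-en-1-yl)-3-methyloxiran-2-yl]-4-formyl-2-oxo-2,5-dihydrofuran-3-yl}methyl acetate
Conditions: Dess–Martin periodinane (1.5 equiv), CH2Cl2, 0 → 25 °C
Reagents that add atoms: none
Why: Dess–Martin oxidation of the primary allylic alcohol gives the C8 aldehyde under neutral conditions that do not touch the acidic C6–H next to the epoxide.

**Step 11**
Reactants: 19 formyl butenolide silyl ether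
Product: 20 {(5R)-4-formyl-5-[(2R,3S)-3-[4-(hydroxymethyl)-3-oxopent-4-en-1-yl]-3-methyloxiran-2-yl]-2-oxo-2,5-dihydrofuran-3-yl}methyl acetate
Conditions: HF·pyridine, pyridine, THF, 0 → 25 °C
Reagents that add atoms: none
Why: Buffered fluoride desilylation removes the allylic silyl ether while epoxide, acetate, lactone and aldehyde survive.

**Step 12**
Reactants: 20 hydroxymethyl enone aldehyde
Product: 21 {(5R)-5-[(2R,3S)-3-[4-(bromomethyl)-3-oxopent-4-en-1-yl]-3-methyloxiran-2-yl]-4-formyl-2-oxo-2,5-dihydrofuran-3-yl}methyl acetate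
Conditions: NBS, Me2S, CH2Cl2, −20 → 0 °C; used crude
Reagents that add atoms: N-bromosuccinimide, O=C1CCC(=O)N1Br
Why: Corey–Kim bromination activates the allylic alcohol as an alkoxysulfonium ion that bromide displaces, without base or acid, so the aldehyde, the epoxide and the C6–H are not disturbed.

**Step 13**
Reactants: 21 bromomethyl enone aldehyde
Product: 23 (4S,5R,6R,8S)-13-acetoxy-4,5-epoxy-8-hydroxy-1-oxogermacra-7(11),10(14)-dien-12,6-olide, via allylchromium dichloride 22 (not isolated)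
Conditions: CrCl2 (8 equiv), THF, 25 °C, syringe-pump addition of 21 over 12 h (final 2 mM); aq. NH4Cl
Reagents that add atoms: none
Why: Chromium-mediated Barbier (Nozaki–Hiyama) macrocyclization, in which two equivalents of divalent chromium turn the electrophilic allylic bromide into 2-acylallylchromium 22 (a carbanion β to the C1 ketone, a homoenolate-type donor) that adds to the C8 aldehyde through a six-membered chair; the tether leaves C6 on the C5 face of the butenolide, so C9 can only reach that face of the s-trans formyl group, which gives 8S, and the allyl transposition leaves the C10=C14 methylene ketone while the cis-epoxide and three sp2 ring atoms pre-fold the chain.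

**Step 14**
Reactants: 23 (8S)-hydroxy macrocycle
Product: 24 (4S,5R,6R,8R)-13-acetoxy-4,5-epoxy-8-(methacryloyloxy)-1-oxogermacra-7(11),10(14)-dien-12,6-olide (target)
Conditions: PPh3, DIAD, methacrylic acid, toluene, 0 → 25 °C (betaine preformed)
Reagents that add atoms: methacrylic acid, C=C(C)C(=O)O
Why: Mitsunobu esterification displaces the activated C8 oxyphosphonium by methacrylate in an SN2 step with clean inversion, turning 8S into the 8R ester of the target under neutral conditions.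

**Compound list**
1 | nerol, (2Z)-3,7-dimethylocta-2,6-dien-1-ol | OC/C=C(C)\CCC=C(C)C | starting material
2 | (2R,3S)-2,3-epoxynerol | CC(C)=CCC[C@]1(C)O[C@@H]1CO | intermediate
3 | 3-[(2S,3R)-3-(hydroxymethyl)-2-methyloxiran-2-yl]propanal | O=CCC[C@]1(C)O[C@@H]1CO | intermediate
4 | 2-bromoprop-2-en-1-ol | C=C(Br)CO | starting material
5 | [(2-bromoprop-2-en-1-yl)oxy](tert-butyl)dimethylsilane | C=C(Br)CO[Si](C)(C)C(C)(C)C | intermediate
6 | {3-[(tert-butyldimethylsilyl)oxy]prop-1-en-2-yl}lithium | [Li]C(=C)CO[Si](C)(C)C(C)(C)C | intermediate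
7 | 1-[(2S,3R)-3-(hydroxymethyl)-2-methyloxiran-2-yl]-4-{[(tert-butyldimethylsilyl)oxy]methyl}pent-4-en-3-ol (C1 epimers) | C=C(CO[Si](C)(C)C(C)(C)C)C(O)CC[C@]1(C)O[C@@H]1CO | intermediate
8 | (2S,3S)-3-(4-{[(tert-butyldimethylsilyl)oxy]methyl}-3-oxopent-4-en-1-yl)-3-methyloxirane-2-carbaldehyde | C=C(CO[Si](C)(C)C(C)(C)C)C(=O)CC[C@]1(C)O[C@@H]1C=O | intermediate
9 | tert-butyldimethyl(prop-2-yn-1-yloxy)silane | C#CCO[Si](C)(C)C(C)(C)C | starting material
10 | lithium acetylide of 9 | [Li]C#CCO[Si](C)(C)C(C)(C)C | intermediate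
11 | methyl 4-[(tert-butyldimethylsilyl)oxy]but-2-ynoate | COC(=O)C#CCO[Si](C)(C)C(C)(C)C | intermediate
12 | iodomagnesium allenolate of methyl 3-iodo-4-(silyloxy)buta-2,3-dienoate | COC(O[Mg]I)=C=C(I)CO[Si](C)(C)C(C)(C)C | intermediate
13 | iodomagnesium alkoxide of methyl (2Z)-4-[(tert-butyldimethylsilyl)oxy]-2-(hydroxymethyl)-3-iodobut-2-enoate | COC(=O)/C(CO[Mg]I)=C(\I)CO[Si](C)(C)C(C)(C)C | intermediate
14 | methyl (2Z)-2-(acetoxymethyl)-4-[(tert-butyldimethylsilyl)oxy]-3-iodobut-2-enoate | COC(=O)/C(COC(C)=O)=C(\I)CO[Si](C)(C)C(C)(C)C | intermediate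
15 | methyl (2Z)-2-(acetoxymethyl)-4-hydroxy-3-iodobut-2-enoate | COC(=O)/C(COC(C)=O)=C(\I)CO | intermediate
16 | alkenylchromium dichloride from 15 (hydroxyl written free) | COC(=O)/C(COC(C)=O)=C(\[Cr](Cl)Cl)CO | intermediate
17 | seco hydroxy ester (6R), a chromium alkoxide in the flask | C=C(CO[Si](C)(C)C(C)(C)C)C(=O)CC[C@]1(C)O[C@@H]1[C@H](O)/C(CO)=C(/COC(C)=O)C(=O)OC | intermediate
18 | {(5R)-5-[(2R,3S)-3-(4-{[(tert-butyldimethylsilyl)oxy]methyl}-3-oxopent-4-en-1-yl)-3-methyloxiran-2-yl]-4-(hydroxymethyl)-2-oxo-2,5-dihydrofuran-3-yl}methyl acetate | C=C(CO[Si](C)(C)C(C)(C)C)C(=O)CC[C@]1(C)O[C@@H]1[C@@H]1OC(=O)C(COC(C)=O)=C1CO | intermediate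
19 | 4-formyl analogue of 18 | C=C(CO[Si](C)(C)C(C)(C)C)C(=O)CC[C@]1(C)O[C@@H]1[C@@H]1OC(=O)C(COC(C)=O)=C1C=O | intermediate
20 | {(5R)-4-formyl-5-[(2R,3S)-3-[4-(hydroxymethyl)-3-oxopent-4-en-1-yl]-3-methyloxiran-2-yl]-2-oxo-2,5-dihydrofuran-3-yl}methyl acetate | C=C(CO)C(=O)CC[C@]1(C)O[C@@H]1[C@@H]1OC(=O)C(COC(C)=O)=C1C=O | intermediate
21 | {(5R)-5-[(2R,3S)-3-[4-(bromomethyl)-3-oxopent-4-en-1-yl]-3-methyloxiran-2-yl]-4-formyl-2-oxo-2,5-dihydrofuran-3-yl}methyl acetate | C=C(CBr)C(=O)CC[C@]1(C)O[C@@H]1[C@@H]1OC(=O)C(COC(C)=O)=C1C=O | intermediate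
22 | allylchromium dichloride from 21 | C=C(C[Cr](Cl)Cl)C(=O)CC[C@]1(C)O[C@@H]1[C@@H]1OC(=O)C(COC(C)=O)=C1C=O | intermediate
23 | (4S,5R,6R,8S)-13-acetoxy-4,5-epoxy-8-hydroxy-1-oxogermacra-7(11),10(14)-dien-12,6-olide | O[C@H]1CC(=C)C(=O)CC[C@]2(C)O[C@@H]2[C@@H]2OC(=O)C(COC(C)=O)=C21 | intermediate
24 | (4S,5R,6R,8R)-13-acetoxy-4,5-epoxy-8-(methacryloyloxy)-1-oxogermacra-7(11),10(14)-dien-12,6-olide | C=C(C)C(=O)O[C@@H]1CC(=C)C(=O)CC[C@]2(C)O[C@@H]2[C@@H]2OC(=O)C(COC(C)=O)=C21 | target

**Step count**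
Total: 14 steps. Longest linear sequence: 10 steps (1, 2, 4, 5, 9, 10, 11, 12, 13, 14); three steps lead to iodide 15 and one to bromide 5.

**Three steps most likely to fail**

Step 13 (ring closure). The ten-membered ring may form slowly against oligomerization, and divalent chromium may reduce the electron-poor formyl butenolide. The C8 configuration rests on a geometric argument (tether on the C5 face, s-trans aldehyde) and has not been modelled. Fallback for the stereochemical outcome, from 21 to 24: if the closure goes through the other aldehyde rotamer, the product is (4S,5R,6R,8R)-13-acetoxy-4,5-epoxy-8-hydroxy-1-oxogermacra-7(11),10(14)-dien-12,6-olide F8. This alcohol is esterified with retention (methacrylic anhydride, DMAP, pyridine, CH2Cl2, 0 °C) to give 24, so either C8 epimer reaches the target by choosing the invertive or the retentive esterification.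

Step 7 (iodo-aldol). Formaldehyde and a tetrasubstituted product are outside the tested scope, and the Z/E ratio is uncertain. Fallback, from 11 (with 8) to 18, installing C13 after the butenolide is made: hydroiodination of 11 with NaI in AcOH (anti addition, Z only), followed in the same pot by aqueous HF in MeCN, gives methyl (2Z)-4-hydroxy-3-iodobut-2-enoate F1. Coupling of F1 with 8 (CrCl2, NiCl2 cat.) gives (5R)-5-[(2R,3S)-3-(4-{[(tert-butyldimethylsilyl)oxy]methyl}-3-oxopent-4-en-1-yl)-3-methyloxiran-2-yl]-4-(hydroxymethyl)furan-2(5H)-one F2. α-Iodination (I2, pyridine, DMAP, CH2Cl2) gives the 3-iodo butenolide F3. Stille coupling of F3 with (acetoxymethyl)tributylstannane under zerovalent palladium (Pd2(dba)3, AsPh3, CuI, DMF, 50 °C) attaches C13 with its acetate and gives 18.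

Step 9 (intermolecular Ni/Cr coupling). Aldehyde 8 carries an enone that divalent chromium or the alkenylchromium may attack, and the Felkin ratio may be modest. Fallback, from 2 (with 15 and 5) to 19, coupling on a simpler aldehyde and building the enone afterwards: Dess–Martin oxidation of 2 gives (2S,3S)-3-methyl-3-(4-methylpent-3-en-1-yl)oxirane-2-carbaldehyde F4. Ni/Cr coupling of F4 with 15 and lactonization gives {(5R)-4-(hydroxymethyl)-5-[(2R,3S)-3-methyl-3-(4-methylpent-3-en-1-yl)oxiran-2-yl]-2-oxo-2,5-dihydrofuran-3-yl}methyl acetate F5. Ozonolysis of the remaining trisubstituted olefin (O3; Me2S) gives the aldehyde {(5R)-4-(hydroxymethyl)-5-[(2R,3S)-3-methyl-3-(3-oxopropyl)oxiran-2-yl]-2-oxo-2,5-dihydrofuran-3-yl}methyl acetate F6. A second Ni/Cr coupling of F6 with vinyl bromide 5 (CrCl2, NiCl2, DMF, 50 °C) gives the allylic alcohol {(5R)-5-[(2R,3S)-3-(4-{[(tert-butyldimethylsilyl)oxy]methyl}-3-hydroxypent-4-en-1-yl)-3-methyloxiran-2-yl]-4-(hydroxymethyl)-2-oxo-2,5-dihydrofuran-3-yl}methyl acetate F7 (C1 epimers). Dess–Martin oxidation of both the C1 carbinol and the C8 primary alcohol of F7 gives 19.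

**Further compounds**
F1 | step 7 | methyl (2Z)-4-hydroxy-3-iodobut-2-enoate | COC(=O)/C=C(\I)CO
F2 | step 7 | (5R)-5-[(2R,3S)-3-(4-{[(tert-butyldimethylsilyl)oxy]methyl}-3-oxopent-4-en-1-yl)-3-methyloxiran-2-yl]-4-(hydroxymethyl)furan-2(5H)-one | C=C(CO[Si](C)(C)C(C)(C)C)C(=O)CC[C@]1(C)O[C@@H]1[C@@H]1OC(=O)C=C1CO
F3 | step 7 | (5R)-5-[(2R,3S)-3-(4-{[(tert-butyldimethylsilyl)oxy]methyl}-3-oxopent-4-en-1-yl)-3-methyloxiran-2-yl]-4-(hydroxymethyl)-3-iodofuran-2(5H)-one | C=C(CO[Si](C)(C)C(C)(C)C)C(=O)CC[C@]1(C)O[C@@H]1[C@@H]1OC(=O)C(I)=C1CO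
F4 | step 9 | (2S,3S)-3-methyl-3-(4-methylpent-3-en-1-yl)oxirane-2-carbaldehyde | CC(C)=CCC[C@]1(C)O[C@@H]1C=O
F5 | step 9 | {(5R)-4-(hydroxymethyl)-5-[(2R,3S)-3-methyl-3-(4-methylpent-3-en-1-yl)oxiran-2-yl]-2-oxo-2,5-dihydrofuran-3-yl}methyl acetate | CC(C)=CCC[C@]1(C)O[C@@H]1[C@@H]1OC(=O)C(COC(C)=O)=C1CO
F6 | step 9 | {(5R)-4-(hydroxymethyl)-5-[(2R,3S)-3-methyl-3-(3-oxopropyl)oxiran-2-yl]-2-oxo-2,5-dihydrofuran-3-yl}methyl acetate | O=CCC[C@]1(C)O[C@@H]1[C@@H]1OC(=O)C(COC(C)=O)=C1CO
F7 | step 9 | {(5R)-5-[(2R,3S)-3-(4-{[(tert-butyldimethylsilyl)oxy]methyl}-3-hydroxypent-4-en-1-yl)-3-methyloxiran-2-yl]-4-(hydroxymethyl)-2-oxo-2,5-dihydrofuran-3-yl}methyl acetate (C1 epimers) | C=C(CO[Si](C)(C)C(C)(C)C)C(O)CC[C@]1(C)O[C@@H]1[C@@H]1OC(=O)C(COC(C)=O)=C1CO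
F8 | step 13 | (4S,5R,6R,8R)-13-acetoxy-4,5-epoxy-8-hydroxy-1-oxogermacra-7(11),10(14)-dien-12,6-olide | O[C@@H]1CC(=C)C(=O)CC[C@]2(C)O[C@@H]2[C@@H]2OC(=O)C(COC(C)=O)=C21
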